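**Retrosynthetic overview**

- The strategy rests on ring carbons C1–C6: C1 (ketone) and C4 (carbinol) are 1,4-oxygens flanking the C2=C3 bis(methoxy) alkene, and C5–C6 is a trans two-carbon unit whose C5 branch is cis to O4. This is the pattern of an endo [4+2] adduct of a 1,4-dioxy-2,3-dimethoxybutadiene with (E)-crotonaldehyde.
- Disconnections: C1'–C2' (alkylzinc/alkenyl iodide Negishi coupling), then C4–C5 and C1–C6 (enantioselective iminium Diels–Alder reaction); the diene comes from a di-O-methyltartrate by partial reduction and double enol silylation.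
- O1 and O4 are told apart by bridging the cis pair O4/O1' as a di-tert-butylsilylene, which leaves only the C1 hydroxyl for oxidation.
- Side chain C2'–C12': C8'–C9' by catalytic asymmetric propargylation of a prenyl-acetate-derived enal, C5'–C6' by Negishi coupling, and both trisubstituted E-alkenes by zirconium-catalysed carboalumination–iodination.
- Ring order: the only carbocycle (C1–C6) is closed in step 3; the dioxasilinane of steps 6–8 is a temporary protecting ring.

Key step: step 3

Remarks: Ring atoms are numbered C1 (ketone of the target), C2 and C3 (methoxy alkene), C4 (carbinol), C5 (chain), C6 (methyl); the chain is C1'–C12' outward.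
Assumption: the facial sense of the two catalytic asymmetric steps (3 and 15) is assigned from the accepted transition-state models; both catalyst enantiomers are available, so a reversed sense would be corrected by exchanging the catalyst enantiomer.

**Ring fragment**

Step 1
Reactants: 1 dimethyl 2,3-di-O-methyl-L-tartrate
Product: 2 (2R,3R)-2,3-dimethoxybutanedial
Conditions: i-Bu2AlH (2.2 equiv), CH2Cl2, −78 °C; MeOH quench, aq. Rochelle salt; crude product dried by toluene azeotrope and used at once
Reagents that add atoms: none
Why: Partial hydride reduction of an α-alkoxy ester should stop at the aldehyde stage at −78 °C because the chelated tetrahedral aluminium hemiacetal survives until work-up, and the two stereocentres are of no consequence since both are erased in step 2.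

Step 2
Reactants: 2 (2R,3R)-2,3-dimethoxybutanedial
Product: 3 (1Z,3Z)-1,4-bis(tert-butyldimethylsilyloxy)-2,3-dimethoxybuta-1,3-diene
Conditions: t-BuMe2SiOTf (2.4 equiv), Et3N (5 equiv), CH2Cl2, 0 °C to rt; pentane, filtration, bulb-to-bulb distillation
Reagents that add atoms: tert-butyldimethylsilyl trifluoromethanesulfonate, CC(C)(C)[Si](C)(C)OS(=O)(=O)C(F)(F)F
Why: Soft enolisation (O-silylation of each formyl group, then loss of the α-proton to the amine) should place each silyloxy group cis to the small methoxy group and trans to the other half of the diene, which is the Z geometry that puts it outside in the s-cis conformer, while any isomer with an inside silyloxy group cannot reach the s-cis form and is a spectator in step 3.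

Step 3
Reactants: 3 (1Z,3Z)-1,4-bis(tert-butyldimethylsilyloxy)-2,3-dimethoxybuta-1,3-diene; 4 (E)-crotonaldehyde
Product: 5 (1R,2R,5S,6R)-2,5-bis(tert-butyldimethylsilyloxy)-3,4-dimethoxy-6-methylcyclohex-3-ene-1-carbaldehyde (formyl on ring C5, methyl on C6, silyloxy groups on C1 and C4; O1, O4 and the formyl group on one face, the methyl on the other)
Conditions: 4 (3 equiv), (2S,5S)-5-benzyl-2-tert-butyl-3-methylimidazolidin-4-one trifluoroacetate (20 mol %), MeCN, H2O (2 equiv), −20 °C; Et3N-buffered silica plug
Reagents that add atoms: none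
Why: The amine salt condenses with 4 to the (E)-iminium ion, whose lowered LUMO meets the HOMO of the fourfold donor-substituted diene in a normal-demand, concerted but asynchronous [4+2] cycloaddition; the closest known reaction type is the imidazolidinone-catalysed Diels–Alder reaction of enals with acyclic 1-acyloxydienes. The six-membered carbocycle is closed intermolecularly by suprafacial formation of C1–C6 and C4–C5, and if the bond to the β-carbon (C1–C6) runs ahead, the oxygen-stabilised allyl cation and the enamine should collapse by six-membered ring closure to the same adduct. The 5,6-trans relation follows from the E geometry of the dienophile and the 1,4-cis relation of the two silyloxy groups from their outside positions in the (Z,Z)-diene, which is symmetric so that no regiochemical question arises. The cis relation of O4 and the C5 formyl group is set by the endo orientation of the iminium unit over C2–C3 of the diene, with the methyl group exo. The absolute configuration is set by the benzyl group of the (2S,5S)-catalyst, which covers one face of the iminium π-system so that the diene adds to the Re face of the β-carbon, giving 6R and 5R. The step needs endo and facial selectivity and survival of the enol silanes; the bulky silyl groups, the low temperature and the small amount of water are chosen to hold back hydrolysis and desilylative Michael addition.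

Step 4
Reactants: 5 cycloadduct aldehyde
Product: 6 [(1S,2R,5S,6R)-2,5-bis(tert-butyldimethylsilyloxy)-3,4-dimethoxy-6-methylcyclohex-3-en-1-yl]methanol (C1' alcohol)
Conditions: NaBH4, MeOH/CH2Cl2, 0 °C
Reagents that add atoms: none
Why: Borohydride reduction of the aldehyde is fast at 0 °C and removes the epimerisable β-silyloxy formyl group before it can enolise or eliminate, without touching any stereocentre.

Step 5
Reactants: 6 bis(silyl ether) alcohol
Product: 7 (1S,4R,5S,6R)-5-(hydroxymethyl)-2,3-dimethoxy-6-methylcyclohex-2-ene-1,4-diol (triol)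
Conditions: n-Bu4NF (2.5 equiv), THF, 0 °C to rt; Et3N-deactivated silica
Reagents that add atoms: none
Why: Fluoride-induced desilylation should cleave both secondary silyl ethers under basic conditions that spare the acid-labile bis-allylic enediol diether.

Step 6
Reactants: 7 triol
Product: 8 O4,O1'-di-tert-butylsilylene derivative of 7 (cis-fused 2,2-di-tert-butyl-1,3,2-dioxasilinane across C4–C5; C1 hydroxyl free)
Conditions: t-Bu2Si(OTf)2 (1.05 equiv), 2,6-lutidine, CH2Cl2, −40 to 0 °C
Reagents that add atoms: di-tert-butylsilyl bis(trifluoromethanesulfonate), CC(C)(C)[Si](OS(=O)(=O)C(F)(F)F)(OS(=O)(=O)C(F)(F)F)C(C)(C)C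
Why: In this cyclic silylene formation the primary O1' should be silylated first and the remaining silyl triflate should close onto the cis O4 to give a six-membered ring, whereas reaching O1 would need a seven-membered ring, so the C1 hydroxyl alone stays free.

Step 7
Reactants: 8 silylene alcohol
Product: 9 silylene-protected enone (C1 ketone; O4 and O1' bridged)
Conditions: Dess–Martin periodinane, pyridine, CH2Cl2, 0 °C
Reagents that add atoms: none
Why: Dess–Martin oxidation of the only free hydroxyl (allylic, secondary) should give the 2,3-dimethoxy enone under buffered conditions, and C6 next to the new ketone already carries its methyl trans to the C5 branch, the more stable arrangement, so epimerisation is not expected.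

Step 8
Reactants: 9 silylene-protected enone
Product: 10 (4R,5S,6R)-4-hydroxy-5-(hydroxymethyl)-2,3-dimethoxy-6-methylcyclohex-2-en-1-one
Conditions: HF·pyridine, pyridine, THF, 0 °C
Reagents that add atoms: none
Why: Fluoride cleavage of the silylene (Si–O exchanged for Si–F) should free O4 and O1' without acid strong enough to harm the vinylogous ester, which after the oxidation no longer ionises readily at C4.

Step 9
Reactants: 10 diol enone
Product: 11 (4R,5R,6R)-4-hydroxy-5-(iodomethyl)-2,3-dimethoxy-6-methylcyclohex-2-en-1-one
Conditions: I2, PPh3, imidazole, CH2Cl2, 0 °C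
Reagents that add atoms: iodine, II
Why: In this Appel-type iodination the SN2 displacement of the alkoxyphosphonium ion should be much faster at the primary C1' than at the hindered secondary C4 carbinol.

Step 10
Reactants: 11 hydroxy iodide
Product: 12 (4R,5R,6R)-5-(iodomethyl)-2,3-dimethoxy-6-methyl-4-(triethylsilyloxy)cyclohex-2-en-1-one
Conditions: Et3SiOTf, 2,6-lutidine, CH2Cl2, −78 °C
Reagents that add atoms: triethylsilyl trifluoromethanesulfonate, CC[Si](CC)(CC)OS(=O)(=O)C(F)(F)F
Why: Silylation of the C4 hydroxyl removes the only acidic proton that could quench the alkylzinc reagent of step 22, and at −78 °C with a hindered pyridine base the ketone should not be enol-silylated.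

**Side chain**

Step 11
Reactants: 13 prenyl acetate
Product: 14 (E)-4-hydroxy-3-methylbut-2-en-1-yl acetate
Conditions: SeO2 (0.5 equiv), t-BuOOH (2 equiv), CH2Cl2, rt; chromatographic removal of the minor enal
Reagents that add atoms: selenium dioxide, O=[Se]=O; tert-butyl hydroperoxide, CC(C)(C)OO
Why: Allylic oxidation by SeO2 (ene reaction followed by [2,3]-sigmatropic shift) should attack the methyl group trans to the chain at the more substituted alkene terminus and so give the E allylic alcohol.

Step 12
Reactants: 14 (E)-4-hydroxy-3-methylbut-2-en-1-yl acetate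
Product: 15 (E)-4-(tert-butyldimethylsilyloxy)-3-methylbut-2-en-1-yl acetate
Conditions: t-BuMe2SiCl, imidazole, DMF, rt
Reagents that add atoms: tert-butyldimethylsilyl chloride, CC(C)(C)[Si](C)(C)Cl
Why: Imidazole-promoted silylation of the primary allylic alcohol (future O12') is routine and leaves the acetate untouched.

Step 13
Reactants: 15 silyl ether acetate
Product: 16 (E)-4-(tert-butyldimethylsilyloxy)-3-methylbut-2-en-1-ol
Conditions: K2CO3 (cat.), MeOH, 0 °C to rt
Reagents that add atoms: none
Why: Base-catalysed transesterification with methanol should remove the acetate while the silyl ether is stable to carbonate.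

Step 14
Reactants: 16 allylic alcohol
Product: 17 (E)-4-(tert-butyldimethylsilyloxy)-3-methylbut-2-enal
Conditions: MnO2 (excess), CH2Cl2, rt
Reagents that add atoms: none
Why: MnO2 oxidises allylic alcohols selectively to enals under neutral conditions that should keep the E geometry and the silyl ether.

Step 15
Reactants: 17 enal; 18 allenylboronic acid pinacol ester
Product: 19 (2E,4S)-1-(tert-butyldimethylsilyloxy)-2-methylhept-2-en-6-yn-4-ol
Conditions: 18 (1.5 equiv), (S)-TRIP [(S)-3,3'-bis(2,4,6-triisopropylphenyl)-1,1'-binaphthyl-2,2'-diyl hydrogen phosphate] (10 mol %), 4 Å MS, toluene, 0 °C; aq. work-up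
Reagents that add atoms: none
Why: In this chiral Brønsted-acid-catalysed propargylation the allenylboronate should add through a six-membered chair transition state with allenyl-to-propargyl transposition, and the (S)-phosphoric acid, bound to the boronate oxygen and the formyl hydrogen, should direct attack to the Si face of the aldehyde to set the 4S carbinol (C9').

Step 16
Reactants: 19 homopropargylic alcohol
Product: 20 (2E,4S)-1,4-bis(tert-butyldimethylsilyloxy)-2-methylhept-2-en-6-yne
Conditions: t-BuMe2SiCl, imidazole, DMF, rt
Reagents that add atoms: tert-butyldimethylsilyl chloride, CC(C)(C)[Si](C)(C)Cl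
Why: Silylation of the secondary allylic alcohol protects O9' against the organoaluminium and organozinc reagents that follow, without touching the stereocentre.

Step 17
Reactants: 20 terminal alkyne
Product: 22 (2E,4S,6E)-1,4-bis(tert-butyldimethylsilyloxy)-7-iodo-2,6-dimethylhepta-2,6-diene, via alkenylalane 21 (not isolated)
Conditions: Me3Al (3 equiv), Cp2ZrCl2 (25 mol %), CH2Cl2, 0 °C to rt; then I2, THF, −30 to 0 °C
Reagents that add atoms: trimethylaluminium, C[Al](C)C; iodine, II
Why: Zirconium-catalysed carboalumination (Negishi) adds methyl and aluminium syn across the terminal alkyne with aluminium on the terminal carbon, and iodinolysis with retention should give the E-alkenyl iodide (C6'=C7'), the trisubstituted alkene and silyl ethers being inert.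

Step 18
Reactants: 23 4-(trimethylsilyl)but-3-yn-1-ol
Product: 24 (4-iodobut-1-yn-1-yl)trimethylsilane
Conditions: I2, PPh3, imidazole, CH2Cl2, 0 °C
Reagents that add atoms: iodine, II
Why: Appel-type iodination converts the primary alcohol to the iodide by SN2 displacement.

Step 19
Reactants: 24 (4-iodobut-1-yn-1-yl)trimethylsilane; 22 alkenyl iodide
Product: 26 (5E,8S,9E)-8,11-bis(tert-butyldimethylsilyloxy)-6,10-dimethyl-1-(trimethylsilyl)undeca-5,9-dien-1-yne, via butynylzinc iodide 25 (not isolated)
Conditions: 24 (1.5 equiv), Zn dust (activated with BrCH2CH2Br and Me3SiCl), LiCl, THF, 40 °C; then 22, Pd(PPh3)4 (5 mol %), THF, rt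
Reagents that add atoms: none
Why: Zinc insertion into the primary iodide gives a homopropargylzinc reagent whose alkyne is masked by silicon, and its Negishi coupling with the alkenyl iodide should form C5'–C6' with retention of the E geometry.

Step 20
Reactants: 26 silylated enyne
Product: 27 (5E,8S,9E)-8,11-bis(tert-butyldimethylsilyloxy)-6,10-dimethylundeca-5,9-dien-1-yne
Conditions: K2CO3, MeOH, rt
Reagents that add atoms: none
Why: Methanolysis cleaves the alkynyl C–Si bond selectively, since the alkynyl anion is a far better leaving group from silicon than an alkoxide and the hindered silyl ethers are stable to carbonate.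

Step 21
Reactants: 27 terminal alkyne
Product: 29 (1E,5E,8S,9E)-8,11-bis(tert-butyldimethylsilyloxy)-1-iodo-2,6,10-trimethylundeca-1,5,9-triene (C2'–C12' alkenyl iodide), via alkenylalane 28 (not isolated)
Conditions: Me3Al (3 equiv), Cp2ZrCl2 (25 mol %), CH2Cl2, 0 °C to rt; then I2, THF, −30 to 0 °C
Reagents that add atoms: trimethylaluminium, C[Al](C)C; iodine, II
Why: A second zirconium-catalysed carboalumination–iodination (Negishi) should install the C3' methyl and the C2' iodide syn-selectively, giving the E-alkenyl iodide while the two existing trisubstituted alkenes do not react.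

**Union and deprotection**

Step 22
Reactants: 12 ring iodide; 29 C2'–C12' alkenyl iodide
Product: 31 (4R,5R,6R)-5-[(2E,6E,9S,10E)-9,12-bis(tert-butyldimethylsilyloxy)-3,7,11-trimethyldodeca-2,6,10-trien-1-yl]-2,3-dimethoxy-6-methyl-4-(triethylsilyloxy)cyclohex-2-en-1-one, via alkylzinc iodide 30 (not isolated)
Conditions: 12 (1.3 equiv), Zn dust (activated with BrCH2CH2Br and Me3SiCl), LiCl, THF, 30 °C; then 29, Pd(PPh3)4 (5 mol %), THF/DMF, rt
Reagents that add atoms: none
Why: Direct zinc insertion into the primary C–I bond should give an alkylzinc iodide that tolerates the ketone, the enol ether and the silyl ethers and has no β-leaving group, and its Negishi coupling with the alkenyl iodide forms C1'–C2' with retention of the E geometry.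

Step 23
Reactants: 31 tris(silyl ether)
Product: 32 (4R,5R,6R)-4-hydroxy-5-[(2E,6E,9S,10E)-9,12-dihydroxy-3,7,11-trimethyldodeca-2,6,10-trien-1-yl]-2,3-dimethoxy-6-methylcyclohex-2-en-1-one (target)
Conditions: HF·pyridine, pyridine, THF, 0 °C to rt
Reagents that add atoms: none
Why: Buffered fluoride desilylation should remove the triethylsilyl and both tert-butyldimethylsilyl ethers in one operation without the strong acid or base that could hydrolyse the vinylogous ester or epimerise C6.

**Compound list**

1 | dimethyl 2,3-di-O-methyl-L-tartrate | COC(=O)[C@H](OC)[C@@H](OC)C(=O)OC | starting material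
2 | (2R,3R)-2,3-dimethoxybutanedial | O=C[C@H](OC)[C@@H](OC)C=O | intermediate
3 | (1Z,3Z)-1,4-bis(tert-butyldimethylsilyloxy)-2,3-dimethoxybuta-1,3-diene | CC(C)(C)[Si](C)(C)O/C=C(\OC)/C(OC)=C/O[Si](C)(C)C(C)(C)C | intermediate
4 | (E)-crotonaldehyde | C/C=C/C=O | starting material
5 | (1R,2R,5S,6R)-2,5-bis(tert-butyldimethylsilyloxy)-3,4-dimethoxy-6-methylcyclohex-3-ene-1-carbaldehyde | COC1=C(OC)[C@H](O[Si](C)(C)C(C)(C)C)[C@H](C=O)[C@@H](C)[C@@H]1O[Si](C)(C)C(C)(C)C | intermediate
6 | [(1S,2R,5S,6R)-2,5-bis(tert-butyldimethylsilyloxy)-3,4-dimethoxy-6-methylcyclohex-3-en-1-yl]methanol | COC1=C(OC)[C@H](O[Si](C)(C)C(C)(C)C)[C@H](CO)[C@@H](C)[C@@H]1O[Si](C)(C)C(C)(C)C | intermediate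
7 | (1S,4R,5S,6R)-5-(hydroxymethyl)-2,3-dimethoxy-6-methylcyclohex-2-ene-1,4-diol | COC1=C(OC)[C@H](O)[C@H](CO)[C@@H](C)[C@@H]1O | intermediate
8 | O4,O1'-di-tert-butylsilylene derivative of 7 (cis-fused dioxasilinane, C1 hydroxyl free) | COC1=C(OC)[C@@H]2O[Si](C(C)(C)C)(C(C)(C)C)OC[C@@H]2[C@@H](C)[C@@H]1O | intermediate
9 | O4,O1'-di-tert-butylsilylene-protected enone (C1 ketone) | COC1=C(OC)[C@@H]2O[Si](C(C)(C)C)(C(C)(C)C)OC[C@@H]2[C@@H](C)C1=O | intermediate
10 | (4R,5S,6R)-4-hydroxy-5-(hydroxymethyl)-2,3-dimethoxy-6-methylcyclohex-2-en-1-one | COC1=C(OC)[C@H](O)[C@H](CO)[C@@H](C)C1=O | intermediate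
11 | (4R,5R,6R)-4-hydroxy-5-(iodomethyl)-2,3-dimethoxy-6-methylcyclohex-2-en-1-one | COC1=C(OC)[C@H](O)[C@H](CI)[C@@H](C)C1=O | intermediate
12 | (4R,5R,6R)-5-(iodomethyl)-2,3-dimethoxy-6-methyl-4-(triethylsilyloxy)cyclohex-2-en-1-one | COC1=C(OC)[C@H](O[Si](CC)(CC)CC)[C@H](CI)[C@@H](C)C1=O | intermediate
13 | prenyl acetate | CC(=O)OCC=C(C)C | starting material
14 | (E)-4-hydroxy-3-methylbut-2-en-1-yl acetate | CC(=O)OC/C=C(\C)CO | intermediate
15 | (E)-4-(tert-butyldimethylsilyloxy)-3-methylbut-2-en-1-yl acetate | CC(=O)OC/C=C(\C)CO[Si](C)(C)C(C)(C)C | intermediate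
16 | (E)-4-(tert-butyldimethylsilyloxy)-3-methylbut-2-en-1-ol | OC/C=C(\C)CO[Si](C)(C)C(C)(C)C | intermediate
17 | (E)-4-(tert-butyldimethylsilyloxy)-3-methylbut-2-enal | O=C/C=C(\C)CO[Si](C)(C)C(C)(C)C | intermediate
18 | allenylboronic acid pinacol ester | C=C=CB1OC(C)(C)C(C)(C)O1 | starting material
19 | (2E,4S)-1-(tert-butyldimethylsilyloxy)-2-methylhept-2-en-6-yn-4-ol | C#CC[C@H](O)/C=C(\C)CO[Si](C)(C)C(C)(C)C | intermediate
20 | (2E,4S)-1,4-bis(tert-butyldimethylsilyloxy)-2-methylhept-2-en-6-yne | C#CC[C@H](O[Si](C)(C)C(C)(C)C)/C=C(\C)CO[Si](C)(C)C(C)(C)C | intermediate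
21 | (E)-alkenyl(dimethyl)alane from 20 (aluminium on C6', methyl on C7') | C[Al](C)/C=C(\C)C[C@H](O[Si](C)(C)C(C)(C)C)/C=C(\C)CO[Si](C)(C)C(C)(C)C | intermediate
22 | (2E,4S,6E)-1,4-bis(tert-butyldimethylsilyloxy)-7-iodo-2,6-dimethylhepta-2,6-diene | I/C=C(\C)C[C@H](O[Si](C)(C)C(C)(C)C)/C=C(\C)CO[Si](C)(C)C(C)(C)C | intermediate
23 | 4-(trimethylsilyl)but-3-yn-1-ol | C[Si](C)(C)C#CCCO | starting material
24 | (4-iodobut-1-yn-1-yl)trimethylsilane | C[Si](C)(C)C#CCCI | intermediate
25 | 4-(trimethylsilyl)but-3-yn-1-ylzinc iodide | C[Si](C)(C)C#CCC[Zn]I | intermediate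
26 | (5E,8S,9E)-8,11-bis(tert-butyldimethylsilyloxy)-6,10-dimethyl-1-(trimethylsilyl)undeca-5,9-dien-1-yne | C[Si](C)(C)C#CCC/C=C(\C)C[C@H](O[Si](C)(C)C(C)(C)C)/C=C(\C)CO[Si](C)(C)C(C)(C)C | intermediate
27 | (5E,8S,9E)-8,11-bis(tert-butyldimethylsilyloxy)-6,10-dimethylundeca-5,9-dien-1-yne | C#CCC/C=C(\C)C[C@H](O[Si](C)(C)C(C)(C)C)/C=C(\C)CO[Si](C)(C)C(C)(C)C | intermediate
28 | (E)-alkenyl(dimethyl)alane from 27 (aluminium on C2', methyl on C3') | C[Al](C)/C=C(\C)CC/C=C(\C)C[C@H](O[Si](C)(C)C(C)(C)C)/C=C(\C)CO[Si](C)(C)C(C)(C)C | intermediate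
29 | (1E,5E,8S,9E)-8,11-bis(tert-butyldimethylsilyloxy)-1-iodo-2,6,10-trimethylundeca-1,5,9-triene | I/C=C(\C)CC/C=C(\C)C[C@H](O[Si](C)(C)C(C)(C)C)/C=C(\C)CO[Si](C)(C)C(C)(C)C | intermediate
30 | ring C1'-zinc iodide from 12 | COC1=C(OC)[C@H](O[Si](CC)(CC)CC)[C@H](C[Zn]I)[C@@H](C)C1=O | intermediate
31 | (4R,5R,6R)-5-[(2E,6E,9S,10E)-9,12-bis(tert-butyldimethylsilyloxy)-3,7,11-trimethyldodeca-2,6,10-trien-1-yl]-2,3-dimethoxy-6-methyl-4-(triethylsilyloxy)cyclohex-2-en-1-one | COC1=C(OC)[C@H](O[Si](CC)(CC)CC)[C@H](C/C=C(\C)CC/C=C(\C)C[C@H](O[Si](C)(C)C(C)(C)C)/C=C(\C)CO[Si](C)(C)C(C)(C)C)[C@@H](C)C1=O | intermediate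
32 | (4R,5R,6R)-4-hydroxy-5-[(2E,6E,9S,10E)-9,12-dihydroxy-3,7,11-trimethyldodeca-2,6,10-trien-1-yl]-2,3-dimethoxy-6-methylcyclohex-2-en-1-one (CNP0109398.2) | COC1=C(OC)[C@H](O)[C@H](C/C=C(\C)CC/C=C(\C)C[C@H](O)/C=C(\C)CO)[C@@H](C)C1=O | target

**Step count**

Total: 23 steps. Longest linear sequence: 12 steps (1 to 32 through steps 1–10, 22 and 23; the side-chain line from 13 through steps 11–17, 19–21, 22 and 23 is equally long).

**Steps most likely to fail**

1. Step 3. Under the protic iminium conditions the bis(enol silane) may be hydrolysed or may add in a desilylative Michael fashion without closing the ring. Endo or facial selectivity may also be insufficient, and the adduct may epimerise at C5 or lose silanol through its enamine. Fallback, setting out from 3 and returning at 6: an aprotic, auxiliary-controlled Diels–Alder reaction of 3 with commercial (S)-4-benzyl-3-[(E)-but-2-enoyl]-1,3-oxazolidin-2-one (C/C=C/C(=O)N1[C@@H](Cc2ccccc2)COC1=O) and Et2AlCl in CH2Cl2 at −78 °C. In the aluminium chelate the benzyl group should shield the same face that the amine catalyst shields, and endo addition should give the N-acyl oxazolidinone cycloadduct F1. Reductive removal of the auxiliary with LiBH4 (THF/MeOH, 0 °C) would give alcohol 6 directly.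

2. Step 22. Zinc insertion into the β-branched iodide may be slow, with competing protonation of the organozinc to a C5 methyl group, and β-hydride elimination may follow transmetalation to palladium. Fallback, setting out from 12 and 29 and returning at 31: a nickel-catalysed reductive cross-electrophile coupling (NiBr2(dme), 4,4'-di-tert-butyl-2,2'-bipyridine, Mn powder, NaI, DMA, rt). Here the alkyl iodide enters as a radical captured at nickel and no organozinc reagent is preformed; ketones and silyl ethers are tolerated and the alkene geometry of the alkenyl halide is normally kept. No new compound arises.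

3. Step 1. The half-reduced aluminium hemiacetal may cyclise onto the second ester and lead to over-reduced lactol-type products, and the dialdehyde may hydrate or oligomerise on aqueous work-up. Fallback, setting out from 1 and returning at 2: full reduction with LiAlH4 (THF, 0 °C) to 2,3-di-O-methyl-L-threitol F2, then Swern oxidation ((COCl)2, DMSO, Et3N, CH2Cl2, −78 °C) with a non-aqueous work-up (pentane, filtration). This should deliver anhydrous 2 for immediate silylation.

**Further compounds**

F1 | step 3 | (S)-4-benzyl-3-{[(1R,2R,5S,6R)-2,5-bis(tert-butyldimethylsilyloxy)-3,4-dimethoxy-6-methylcyclohex-3-en-1-yl]carbonyl}-1,3-oxazolidin-2-one | COC1=C(OC)[C@H](O[Si](C)(C)C(C)(C)C)[C@H](C(=O)N2[C@@H](Cc3ccccc3)COC2=O)[C@@H](C)[C@@H]1O[Si](C)(C)C(C)(C)C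
F0 | step 22 | none | none
F2 | step 1 | (2S,3S)-2,3-dimethoxybutane-1,4-diol (2,3-di-O-methyl-L-threitol) | OC[C@H](OC)[C@@H](OC)CO
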